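## Structural features

The target is bis(2,3,6-tribromo-4,5-dihydroxyphenyl)methane, C13H6Br6O4: two identical, hexasubstituted benzene rings joined only by one CH2 group. Numbering each ring from the carbon that holds the bridge, C1 carries CH2, C2, C3 and C6 carry bromine, and the adjacent carbons C4 and C5 carry the hydroxyls of a catechol. The molecule is achiral and has no stereocentre; the only stereocentres of the plan are the transient cis pair C4/C5 of each ring at the dihydro stage, and they vanish on aromatisation. The fragile parts are the catechols (easily oxidised to o-quinones, above all as catecholates in air), the bridging CH2 (para to the C4 hydroxyl of both rings, hence a 4-hydroxybenzyl carbon open to ipso attack by electrophiles and to quinone methide formation), and the six aryl C–Br bonds (which exclude hydrogenation catalysts, dissolving metals and late organolithium chemistry). The real difficulty is not the thirteen-carbon skeleton but the regiospecific placement of six substituents per ring, in particular bromine at C2 and C6 on both sides of the bridge, without ever treating an electron-rich bis-phenol with bromine. The key step exploits the contiguous carbons C6–C1–C2–C3 (Br, CH2, Br, Br), which have exactly the substitution of the four carbons of a 2,4,5-tribromo-3-alkylthiophene, while C4–C5 is a two-carbon unit with two cis oxygens; each benzene ring can therefore be built from a thiophene-derived diene and a C2O2 alkene, with sulfur as a placeholder that leaves as SO2.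

## Logic of the disconnections

15 ⇒ 13 (through 14). No skeletal bond is cut; two hydrogens are returned to C4 and C5 of each ring, so that the arenes become cyclohexa-1,3-dienes carrying a cis-diol. A non-aromatic six-membered ring of this kind is what a cycloaddition delivers, which the catechol itself is not. The gain is a change of problem, from hexasubstituted arene synthesis to ring construction. The forward step must remove hydrogen without removing oxygen, so the oxidant has to act at the carbinol carbon under non-acidic conditions; overshooting to the dione level 14 is tolerable because a mild reductant returns it to 15.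

13 ⇒ 12. The cis hydroxyls of each ring are tied back into a five-membered carbonate (four acyl C–O bonds are the ones made and broken). This is the form in which the two oxygens arrive with the C2 unit, and it leaves no free hydroxyl during the thermal step. The forward cleavage must attack the carbonate carbonyl faster than anything removes a ring hydrogen, and must never meet acid, since the dihydrodiol dehydrates to a phenol under acid.

12 ⇒ 7 + two 8 (through 11, 10 and 9). The bonds C3–C4 and C5–C6 of each ring are cut, four C–C bonds in all, and SO2 is put back between C3 and C6. These cuts separate the two oxygenated carbons from the chain C6–C1–C2–C3, which becomes the carbon chain of a fully substituted thiophene dioxide. Two rings and four stereocentres disappear and one symmetric bis-diene plus a commercial C2O2 alkene remain. The forward step has to succeed twice in one molecule, stop at one addition per ring, and keep the dihydro oxidation level; regiochemistry is not an issue because 8 is symmetric.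

7 ⇒ 6. The four S=O bonds are cut. The aromatic thiophene is the stable storage form of the diene and the form on which substitution chemistry is possible. The forward oxidation needs a strongly electrophilic oxygen donor because each sulfur is deactivated by three bromines; full substitution of both rings is kept because it is what prevents the dioxide from dimerising.

6 ⇒ 5. Six C–Br bonds are cut. All six ring positions of 5 that carry hydrogen are exactly the positions that must carry bromine, so exhaustive halogenation has no regiochemical question and no phenol is present when bromine is used. The forward step must be ionic (dark) so that the CH2 bridge is untouched, and forcing enough to fill the two β-positions.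

5 ⇒ 4. The bridging C–H is traced back to C–OH. The carbinol is the direct product of a carbonyl addition. The forward deoxygenation must trap the doubly thienylic cation with hydride faster than it alkylates a free α-position.

4 ⇒ 1 + 2 (through 3). The bond between the bridge carbon and C3 of one thiophene is cut. Both halves are commercial 3-substituted thiophenes, so the β,β′-attachment is bought, not made by substitution, which would go α. The forward step requires the β-metalated thiophene to be kept cold so that the metal does not migrate to the α-position.

## Other disconnections considered

Alternative 1: The cut is at the two aryl–CH2 bonds, the bridge carbon coming from a formate.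
- Forward key step: 1,2,5-tribromo-3,4-dimethoxybenzene A1 would be magnesiated at its only C–H with TMPMgCl·LiCl (2,2,6,6-tetramethylpiperidinylmagnesium chloride–lithium chloride), and two equivalents would add to ethyl formate A2 to give bis(2,3,6-tribromo-4,5-dimethoxyphenyl)methanol A3. Ionic deoxygenation and cleavage of four methyl ethers with BBr3 would follow.
- In favour: it is convergent and symmetric, the bromine pattern is fixed on a simple benzene before coupling, and no intermediate is sensitive (no dihydroarene, no sulfone, no peracid).
- Against: A1 has its lone hydrogen para to a methoxy group, the position that electrophilic bromination fills first, so it needs an indirect preparation. The arylmagnesium has bromine on both ortho carbons and can expel a magnesium halide to form an aryne on warming, yet the second addition, which creates a tetra-ortho-substituted carbinol, is the one that wants warmth. A3 should ionise reluctantly, because six bromines withdraw and the para methoxy group is twisted out of conjugation, so the deoxygenation is not trivial.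
- Comparison: structurally it forms the bridge bonds and leaves the rings intact, whereas the chosen plan forms the rings. In step count it is the equal of the chosen plan or slightly better, and in robustness of intermediates it is better. It is worse in that its risk sits in the most crowded bond of the molecule and it ends with a fourfold ether cleavage, which the chosen plan avoids.

Alternative 2: The cut is at C3–Br and C6–Br of each ring, together with the ring unsaturation (catechol traced back to a cyclohexane-1,2-dione).
- Forward key step: 4,4'-methylenebis(cyclohexane-1,2-dione) A4 with six equivalents of Br2 in acetic acid would be brominated at both α-carbons of each ring and lose HBr, to give bis(2,5-dibromo-3,4-dihydroxyphenyl)methane A5.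
- In favour: there are no protecting groups, the two bromines are placed by the carbonyls and not by directing effects, and aromatisation needs no separate oxidant and passes through no stereocentres. On these points it is better than the chosen plan.
- Against: A5 is not the target, since C2 of each ring still carries hydrogen. The remaining two brominations must be done on a free bis-catechol whose bridge carbon is para to a hydroxyl, which invites ipso attack with fission of the diarylmethane and oxidation to o-quinones. A4 is not a commercial compound and needs its own multistep preparation.
- Comparison: both plans reach free catechols without ethers, so they are equal there. If the last two brominations could be run in the same flask, the end-game would be shorter than that of the chosen plan, a real advantage. The chosen plan, however, installs all six bromines before any phenol exists, and its precursor comes from two cheap thiophenes, so overall Alternative 2 should not be shorter and is less secure at the last step.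

Alternative 3: The cut is at the C1–CH2 bond of one ring and the adjacent C2–Br bond of the same ring, both formed on an aryne.
- Forward key step: 3,6-dibromo-2-iodo-4,5-dimethoxyphenyl 4-chlorobenzenesulfonate A6 would undergo iodine–magnesium exchange with iPrMgCl at −78 °C and lose the sulfonate to give 3,6-dibromo-4,5-dimethoxybenzyne A7. (2,3,6-Tribromo-4,5-dimethoxybenzyl)magnesium chloride A8 would add, and the resulting arylmagnesium would be brominated with BrCl2C–CCl2Br to give bis(2,3,6-tribromo-4,5-dimethoxyphenyl)methane A9. Ether cleavage would end the route.
- In favour: two bonds on neighbouring carbons are made in one operation, A7 is symmetric so the addition has no regiochemistry, the bridge arrives at the right oxidation level, and A9 is one step of a well-known type from the target. In the way it solves the C2–Br problem it is the equal of the chosen plan.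
- Against: A6 and A8 are different, heavily functionalised arenes that each need a separate multistep preparation. The exchange reagent must touch only the iodide in the presence of five aryl bromides. A8 is prone to Wurtz coupling when made and is hindered by two ortho bromines. The arylmagnesium formed after addition has bromine on the next carbon and could eliminate to a second aryne.
- Comparison: mechanistically it is elegant and avoids any oxidation-level management, which is better than the chosen plan. In step economy and in the number of chemoselectivity demands it is worse, and it ends with a fourfold ether cleavage.

Key step: step 5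

Remark on stereochemistry: 12 and 13 should form as two cis,cis diastereomers (a C2-symmetric racemate and a meso form) that differ only in the relative sense of the two remote rings and converge on 15. The names cover both, the SMILES strings show one enantiomer of the C2-symmetric form, and in 9 and 11 the endo or exo orientation at the sulfur bridge is left open.

Remark on bookkeeping: partly brominated and partly oxidised members of the series in steps 3 and 4 are stages of one repeated reaction at equivalent sites and are not numbered.

## Route

Step 1
Reactants: 1 3-bromothiophene; 2 thiophene-3-carbaldehyde
Product: 4 di(thiophen-3-yl)methanol, via 3-thienyllithium 3 (not isolated)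
Conditions: n-BuLi (1.05 equiv), Et2O, −78 °C; then 2, −78 °C; aq NH4Cl at −78 °C
Reagents that add atoms: none
Why: Bromine–lithium exchange in ether at −78 °C gives the β-lithiothiophene, which keeps its position as long as it stays cold, and its 1,2-addition to the aldehyde sets the β,β′-linkage that substitution chemistry on thiophene could not deliver. The carbinol carbon bears two identical rings and is not a stereocentre.

Step 2
Reactants: 4 di(thiophen-3-yl)methanol
Product: 5 di(thiophen-3-yl)methane
Conditions: Et3SiH (3 equiv), CF3CO2H, CH2Cl2, 0 °C, slow addition of 4
Reagents that add atoms: none
Why: Ionic hydrogenation: the acid ionises the doubly thienylic carbinol and the silane hydride traps the cation. Slow addition in the cold keeps the cation dilute, which should suppress Friedel–Crafts attack on free α-positions, and the short cold exposure should leave the thiophene rings unreduced.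

Step 3
Reactants: 5 di(thiophen-3-yl)methane
Product: 6 bis(2,4,5-tribromothiophen-3-yl)methane
Conditions: Br2 (8 equiv), AcOH/CHCl3, rt → 60 °C, dark
Reagents that add atoms: bromine, BrBr
Why: Electrophilic aromatic bromination, in which the four α-positions should react first and the two β-positions on warming, as in the exhaustive bromination of 3-alkylthiophenes. Every ring C–H is replaced, so no regiochemistry arises, and exclusion of light keeps the CH2 bridge out of radical bromination.

Step 4
Reactants: 6 bis(2,4,5-tribromothiophen-3-yl)methane
Product: 7 3,3'-methylenebis(2,4,5-tribromothiophene 1,1-dioxide)
Conditions: (CF3CO)2O, urea·H2O2, MeCN/CH2Cl2, 0 °C → rt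
Reagents that add atoms: trifluoroperacetic acid, OOC(=O)C(F)(F)F (formed in the flask from trifluoroacetic anhydride, O=C(OC(=O)C(F)(F)F)C(F)(F)F, and urea–hydrogen peroxide, NC(N)=O.OO)
Why: Electrophilic S-oxidation with trifluoroperacetic acid is the reaction by which tetrahalothiophenes are converted into isolable 1,1-dioxides. Full substitution of both rings blocks the self-dimerisation of less substituted thiophene dioxides, and the anhydrous peracid from solid urea–H2O2 avoids concentrated aqueous peroxide.

Step 5
Reactants: 7 3,3'-methylenebis(2,4,5-tribromothiophene 1,1-dioxide); 8 vinylene carbonate
Product: 12 bis(cis-4,6,7-tribromo-2-oxo-3a,7a-dihydro-1,3-benzodioxol-5-yl)methane, via first bridged sulfone adduct 9 (not isolated), via monodiene monosulfone 10 (not isolated), via second bridged sulfone adduct 11 (not isolated)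
Conditions: 8 (6 equiv), BHT (cat.), PhMe, 110 °C, N2 sweep
Reagents that add atoms: none
Why: Each tribromothiophene dioxide ring is a non-aromatic, electron-poor diene held s-cis in a five-membered ring, and it should add the cis-alkene of 8 in a concerted, suprafacial [4+2] cycloaddition across its two sulfur-bound carbons to give the 7-thiabicyclo[2.2.1]hept-2-ene 7,7-dioxide 9. This bridged sulfone should lose SO2 at the reaction temperature by a cheletropic step to give the cyclohexa-1,3-diene ring of 10, and the same two events on the second ring (11, then 12) complete the twofold annulation. The closest known reaction type is the Diels–Alder/SO2-extrusion annulation of tetrahalothiophene 1,1-dioxides with alkenes, together with the use of vinylene carbonate as dienophile toward perhalogenated dienes. Each six-membered ring thus closes by an intermolecular [4+2] cycloaddition that forms C3–C4 and C5–C6 together, and it appears as a carbocyclic diene once the one-atom sulfur bridge has left. The two new CH–O stereocentres of each ring are cis because the alkene geometry, held by the carbonate ring, is transferred suprafacially; the endo or exo orientation of the adduct is of no consequence, since the bridgeheads become sp2 when SO2 leaves, and the relative configuration of the two remote rings is neither controlled nor needed. No regioselectivity is required because 8 is symmetric. What the step needs is one addition per ring and retention of the dihydro oxidation level: the product diene is tetrasubstituted, flanked by two sp3 carbons and has no SO2 to lose, so it should be far less reactive than the sulfone, and the neutral medium, free of acid and base, gives the carbonate no path to leave with aromatisation. BHT holds back radical polymerisation of 8.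

Step 6
Reactants: 12 bis(cis-4,6,7-tribromo-2-oxo-3a,7a-dihydro-1,3-benzodioxol-5-yl)methane
Product: 13 bis(cis-2,5,6-tribromo-3,4-dihydroxycyclohexa-1,5-dien-1-yl)methane
Conditions: K2CO3 (0.2 equiv), MeOH, 0 °C; pH 7 buffer work-up
Reagents that add atoms: none
Why: Base-catalysed transesterification: methoxide adds to the strained five-membered carbonate carbonyl and releases the diol as dimethyl carbonate is formed. The C–O bonds at the stereocentres are not touched, so both rings stay cis, and cis-dihydrodiols tolerate mild base, whereas acid, which would dehydrate them to phenols, is excluded up to and including the work-up.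

Step 7
Reactants: 13 bis(cis-2,5,6-tribromo-3,4-dihydroxycyclohexa-1,5-dien-1-yl)methane
Product: 15 bis(2,3,6-tribromo-4,5-dihydroxyphenyl)methane, via bis(o-quinone) 14 (not isolated)
Conditions: IBX (2-iodoxybenzoic acid, 4.5 equiv), DMSO, rt; then aq Na2S2O4, EtOAc, rt
Reagents that add atoms: none
Why: IBX oxidises vicinal diols at the carbinol carbon without cleaving the C–C bond; oxidation of one carbinol per ring followed by enolisation brings the ring to the aromatic catechol level, and further oxidation takes it to the o-quinone 14. Dithionite then returns every ring to the catechol, so the four sp3 centres are erased, no C–O bond is lost, and a ring that resists the second oxidation is already at the level of 15.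

## Compound list

1 | 3-bromothiophene | Brc1ccsc1 | starting material
2 | thiophene-3-carbaldehyde | O=Cc1ccsc1 | starting material
3 | 3-thienyllithium (thiophen-3-yllithium) | [Li]c1ccsc1 | intermediate
4 | di(thiophen-3-yl)methanol | OC(c1ccsc1)c1ccsc1 | intermediate
5 | di(thiophen-3-yl)methane | C(c1ccsc1)c1ccsc1 | intermediate
6 | bis(2,4,5-tribromothiophen-3-yl)methane | Brc1sc(Br)c(Cc2c(Br)sc(Br)c2Br)c1Br | intermediate
7 | 3,3'-methylenebis(2,4,5-tribromothiophene 1,1-dioxide) | O=S1(=O)C(Br)=C(CC2=C(Br)S(=O)(=O)C(Br)=C2Br)C(Br)=C1Br | intermediate
8 | vinylene carbonate (1,3-dioxol-2-one) | O=C1OC=CO1 | starting material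
9 | first bridged sulfone adduct: one ring of 7 converted into a 1,2,4-tribromo-7-thiabicyclo[2.2.1]hept-2-ene 7,7-dioxide whose C5 and C6 carry a cis-fused cyclic carbonate and whose C3 carries the CH2 leading to the untouched 2,4,5-tribromothiophene 1,1-dioxide ring | O=C1O[C@@H]2[C@H](O1)C3(Br)C(Br)=C(CC4=C(Br)S(=O)(=O)C(Br)=C4Br)C2(Br)S3(=O)=O | intermediate
10 | monodiene monosulfone: cis-4,6,7-tribromo-5-[(2,4,5-tribromo-1,1-dioxidothiophen-3-yl)methyl]-3a,7a-dihydro-1,3-benzodioxol-2-one | O=C1O[C@H]2C(Br)=C(CC3=C(Br)S(=O)(=O)C(Br)=C3Br)C(Br)=C(Br)[C@H]2O1 | intermediate
11 | second bridged sulfone adduct: 10 in which the thiophene dioxide ring has become the same carbonate-fused 1,2,4-tribromo-7-thiabicyclo[2.2.1]hept-2-ene 7,7-dioxide as in 9 | O=C1O[C@H]2C(Br)=C(CC3=C(Br)C4(Br)[C@H]5OC(=O)O[C@H]5C3(Br)S4(=O)=O)C(Br)=C(Br)[C@H]2O1 | intermediate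
12 | bis(cis-4,6,7-tribromo-2-oxo-3a,7a-dihydro-1,3-benzodioxol-5-yl)methane | O=C1O[C@H]2C(Br)=C(CC3=C(Br)[C@@H]4OC(=O)O[C@@H]4C(Br)=C3Br)C(Br)=C(Br)[C@H]2O1 | intermediate
13 | bis(cis-2,5,6-tribromo-3,4-dihydroxycyclohexa-1,5-dien-1-yl)methane | O[C@H]1C(Br)=C(CC2=C(Br)[C@H](O)[C@H](O)C(Br)=C2Br)C(Br)=C(Br)[C@H]1O | intermediate
14 | 4,4'-methylenebis(3,5,6-tribromocyclohexa-3,5-diene-1,2-dione) | O=C1C(=O)C(Br)=C(CC2=C(Br)C(=O)C(=O)C(Br)=C2Br)C(Br)=C1Br | intermediate
15 | bis(2,3,6-tribromo-4,5-dihydroxyphenyl)methane | Oc1c(O)c(Br)c(Cc2c(Br)c(O)c(O)c(Br)c2Br)c(Br)c1Br | target

## Step count and least certain steps

Total step count: 7. Longest linear sequence: 7 steps (from 1 and 2 to 15; 8 enters at step 5).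

Step 5 (key step).
- What may go wrong: incomplete twofold reaction. 8 is only a moderately reactive 2π partner and every diene terminus carries bromine, so the second ring may need prolonged heating. During that time the ring that has already formed can aromatise by eliminating its carbonate oxygen, 8 can polymerise, or 7 can shift a proton from its doubly activated CH2.
- Fallback, setting out from 7 and returning at 15: the electron-rich enediol diether 2,3-dihydro-1,4-dioxine, better matched to the electron-poor diene, should add at lower temperature (PhMe, 40–80 °C) with loss of SO2 to give bis(cis-5,7,8-tribromo-2,3,4a,8a-tetrahydro-1,4-benzodioxin-6-yl)methane F1. Dehydrogenation with DDQ (2,3-dichloro-5,6-dicyano-1,4-benzoquinone) over suspended NaHCO3 in PhCl at 100 °C, helped by the ether oxygen at each ring-fusion carbon, should give bis(5,7,8-tribromo-2,3-dihydro-1,4-benzodioxin-6-yl)methane F2. Cleavage of the two ethylene bridges with BBr3 (CH2Cl2, 0 °C → rt, then water) gives 15. The price is an ether cleavage that the main route avoids.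

Step 7.
- What may go wrong: loss of a ring oxygen by dehydration of the dihydrodiol in the mildly acidic IBX medium (aromatisation to a phenol), or a proton shift in the fully oxidised material through the CH2 that lies between two quinone rings, giving a quinone methide that takes up water before the reductant is added.
- Fallback, setting out from 12 and returning at 15: the rings are aromatised before the oxygens are unmasked. Dehydrogenation of 12 with DDQ (PhCl, reflux) by hydride abstraction at the ring-fusion carbons should give bis(4,6,7-tribromo-2-oxo-1,3-benzodioxol-5-yl)methane F3. As an aryl carbonate, F3 can neither dehydrate nor be over-oxidised, and it is cleaved by K2CO3 (cat.) in degassed MeOH followed by dilute HCl to give 15. This order also takes the base-sensitive dihydro stage of step 6 out of the route.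

Step 4.
- What may go wrong: incomplete oxidation of the second, equally deactivated sulfur, and decay of 7 during a long oxidation by proton shift from the CH2 between two electron-poor dienes.
- Fallback, setting out from 6 and returning at 10: the twofold problem is divided. Limited oxidant (about two oxygen equivalents) should give 2,4,5-tribromo-3-[(2,4,5-tribromothiophen-3-yl)methyl]thiophene 1,1-dioxide F4, separated from recovered 6. Cycloaddition of F4 with 8 (PhMe, 110 °C, loss of SO2) should give cis-4,6,7-tribromo-5-[(2,4,5-tribromothiophen-3-yl)methyl]-3a,7a-dihydro-1,3-benzodioxol-2-one F5. The bromine-deactivated diene and the carbonate of F5 should tolerate the peracid, so a second oxidation with trifluoroperacetic acid gives 10, which then runs through the second half of step 5 to 12. No molecule then ever carries two sulfone dienes.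

## Further compounds

F1 | step 5 | bis(cis-5,7,8-tribromo-2,3,4a,8a-tetrahydro-1,4-benzodioxin-6-yl)methane | C1CO[C@H]2C(Br)=C(CC3=C(Br)[C@@H]4OCCO[C@@H]4C(Br)=C3Br)C(Br)=C(Br)[C@H]2O1
F2 | step 5 | bis(5,7,8-tribromo-2,3-dihydro-1,4-benzodioxin-6-yl)methane | Brc1c(Br)c2OCCOc2c(Br)c1Cc1c(Br)c(Br)c2OCCOc2c1Br
F3 | step 7 | bis(4,6,7-tribromo-2-oxo-1,3-benzodioxol-5-yl)methane | O=C1Oc2c(O1)c(Br)c(Cc3c(Br)c(Br)c4OC(=O)Oc4c3Br)c(Br)c2Br
F4 | step 4 | 2,4,5-tribromo-3-[(2,4,5-tribromothiophen-3-yl)methyl]thiophene 1,1-dioxide | O=S1(=O)C(Br)=C(Cc2c(Br)sc(Br)c2Br)C(Br)=C1Br
F5 | step 4 | cis-4,6,7-tribromo-5-[(2,4,5-tribromothiophen-3-yl)methyl]-3a,7a-dihydro-1,3-benzodioxol-2-one | O=C1O[C@H]2C(Br)=C(Cc3c(Br)sc(Br)c3Br)C(Br)=C(Br)[C@H]2O1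
A1 | alternative 1 | 1,2,5-tribromo-3,4-dimethoxybenzene | COc1c(OC)c(Br)c(Br)cc1Br
A2 | alternative 1 | ethyl formate | CCOC=O
A3 | alternative 1 | bis(2,3,6-tribromo-4,5-dimethoxyphenyl)methanol | COc1c(OC)c(Br)c(C(O)c2c(Br)c(OC)c(OC)c(Br)c2Br)c(Br)c1Br
A4 | alternative 2 | 4,4'-methylenebis(cyclohexane-1,2-dione) | O=C1CCC(CC2CCC(=O)C(=O)C2)CC1=O
A5 | alternative 2 | bis(2,5-dibromo-3,4-dihydroxyphenyl)methane | Oc1c(O)c(Br)c(Cc2cc(Br)c(O)c(O)c2Br)cc1Br
A6 | alternative 3 | 3,6-dibromo-2-iodo-4,5-dimethoxyphenyl 4-chlorobenzenesulfonate | COc1c(OC)c(Br)c(OS(=O)(=O)c2ccc(Cl)cc2)c(I)c1Br
A7 | alternative 3 | 3,6-dibromo-4,5-dimethoxybenzyne | COC1=C(Br)C#CC(Br)=C1OC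
A8 | alternative 3 | (2,3,6-tribromo-4,5-dimethoxybenzyl)magnesium chloride | COc1c(OC)c(Br)c(C[Mg]Cl)c(Br)c1Br
A9 | alternative 3 | bis(2,3,6-tribromo-4,5-dimethoxyphenyl)methane | COc1c(OC)c(Br)c(Cc2c(Br)c(OC)c(OC)c(Br)c2Br)c(Br)c1Br
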